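The numbers in the tables were generated by integration from invented constants, noise included.

A small charge of second end groups, 0.0788 M against 0.075 M of first end groups, or 1.05 equivalents, is what the dawn flask has to work with, and I want to know what it holds at 4.0 h.

| flask | first end groups | second end groups | protic impurity | remark | time |
|---|---|---|---|---|---|
| dawn | 0.075 M | 0.0788 M (in portions, 4) | 0.0375 M | the very flask that is asked about, followed so far; portions every 10 min |  |
| midnight | 0.11 M | 0.0788 M (in portions, 4) | 0.0375 M | run made earlier; portions every 10 min |  |
| flask | 0.075 M | 0.0788 M (in portions, 4) | 0.0375 M | the portions of second end groups follow each other after 10 min, the first at the start | 4.0 h |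

| run | time / min | rings / % | links / % | first end groups / % | over-reaction product / % |
|---|---|---|---|---|---|
| dawn | 12.0 | 21.4 | 3.1 | 65.8 | 0.5 |
| dawn | 25.0 | 36.8 | 5.0 | 40.8 | 1.2 |
| dawn | 40.0 | 47.9 | 6.6 | 23.5 | 3.7 |
| dawn | 50.0 | 52.0 | 6.7 | 16.4 | 5.4 |
| dawn | 60.0 | 55.5 | 5.3 | 12.6 | 6.8 |
| dawn | 80.0 | 59.6 | 4.5 | 7.1 | 9.5 |
| midnight | 6.00 | 12.5 | 1.8 | 80.6 | 0 |
| midnight | 20.0 | 30.1 | 2.8 | 53.9 | 0.6 |
| midnight | 30.0 | 39.5 | 3.7 | 38.0 | 1.9 |
| midnight | 50.0 | 51.4 | 4.2 | 19.9 | 4.4 |
| midnight | 80.0 | 58.2 | 3.0 | 12.0 | 6.1 |
| midnight | 90.0 | 58.7 | 1.5 | 11.3 | 6.8 |

(standard deviation of a reading: 0.3 percentage points)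

- the species that holds most of what was charged as first end groups, at 4.0 h (first end groups / links / rings / over-reaction product)
- the largest share itself, whichever of these holds it, in percent of the first end groups charged

- the numbers in the tables scatter by 0.3 percentage points (one standard deviation)
- a reading or a percentage of first end groups is of its free form alone

I carry one number, the ring share (the selectivity): rings divided by rings plus links plus over-reaction product. In the dawn run at 80.0 min it reads 81.0 %. The midnight run at 90.0 min, with 0.716 equivalents, reads 87.6 %, so in these two runs the share reads lower at the higher equivalents.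

Now I climb the time scales of the dawn flask. Portions come every 10 min, and free first end groups show a half-life of 23.2 min between 40.0 min and 80.0 min, longer than that interval. Links read 6.7 % at 50.0 min and 4.5 % at 80.0 min. The part missing from the four columns stands at 18.3 % at 40.0 min and 19.3 % at 80.0 min, so I treat it as a store that opens late, if at all.

From 80.0 min to 4.0 h lie 6.91 half-lives, so I let what is free react and split by the share. With the store shut, that gives rings 65.3 %, and they lead, since the share is above one half. I commit to rings, somewhat above that figure.

The forecast says rings at 67 %, holding that “Over-reaction tracks links, not rings, so rings should be stable”.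

The dawn flask gives rings at 71.3 %, and the dormant form, which is the store, holds 11.4 % at 4.00 h. The ring share there is 82.9 %. The carried 81.0 %, put on the 85.9 % that stands as rings, links and over-reaction product, gives 69.6 %.

    first end groups + second end groups → links (k = 17.0 L mol⁻¹ h⁻¹)
    first end groups + second end groups → rings, rate k2*[first end groups] as long as [second end groups] is above zero (k = 1.35 h⁻¹)
    first end groups ⇌ dormant form (K = 1.80, k = 0.590 h⁻¹)
    second end groups + protic impurity → quenched reagent (k = 12.6 L mol⁻¹ h⁻¹)
    links → over-reaction product (k = 1.44 h⁻¹)

A neighbour flask, like the dawn flask but charged with 0.13 M of second end groups, has 1.73 equiv, and the line through my two read shares, taken in equivalents, gives a share of 67.5 %. It comes out with rings 59.2 % and a share of 65.9 %.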